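**Retrosynthetic overview**

1. Theasinensin B ⇐ global hydrogenolysis ⇐ mono-galloylation of the C2-symmetric deca-O-benzyl bis(epigallocatechin) biaryl, whose two C3–OH groups are homotopic ⇐ hydride reduction of the corresponding bis(flavan-3-one).
2. Key disconnection, on both halves at once: the C4–C4a bond and the C3 carbonyl of each pyran ring ⇐ a bis(aryl propargyl ether), by gold-catalysed alkyne oxidation and arene capture. The C2–O1 bonds ⇐ two-fold Mitsunobu inversion with two molecules of 3,5-bis(benzyloxy)phenol; the propargylic carbinols ⇐ asymmetric alkynylation of a biaryl dialdehyde.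
3. Enabling feature: ring A is a phloroglucinol ring (oxygen on C5, C7 and C8a). Its precursor, a 3,5-bis(benzyloxy)phenoxy group on C2, therefore has two equivalent ortho carbons, each ortho/para to three oxygens; either one becomes C4a, and the two alkyne carbons map onto C3 (oxygen from an N-oxide) and C4.
4. Biaryl ⇐ ellagic acid, which already holds the B–B′ bond, all six B-ring oxygens and, as its two lactone carbonyl carbons, both future C2 atoms. The axis is fixed when its second lactone is opened by oxazaborolidine–borane reduction.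
5. Ring order: rings B and B′ come from ellagic acid; rings A and A′ and the galloyl ring are bought as arenes. The only rings closed are the two pyran rings, one after the other in one operation; they are homotopic, so the pyran ring of the half that is later galloylated is the last ring of the skeleton to be closed, and no ring is formed afterwards.

Key step: step 7

Remark (assumption): the SMILES carries no descriptor for the tetra-ortho-substituted B–B′ axis. The natural atropisomer (aR, the R-biphenyl of theasinensins A to C) is taken as the target; the SMILES strings below likewise cannot show the axis, so it is given in the names.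

**Route**

Step 1
Reactants: 1 ellagic acid
Product: 2 3,3′,4,4′-tetra-O-benzylellagic acid
Conditions: BnBr (excess), K2CO3, Bu4NI (cat.), DMF, 80 °C
Reagents that add atoms: benzyl bromide, BrCc1ccccc1
Why: Williamson ether synthesis on the four phenols, in which K2CO3 deprotonates the phenols but should not open the two aryl lactones, which are kept as the handles for step 2.

Step 2
Reactants: 2 3,3′,4,4′-tetra-O-benzylellagic acid
Product: 4 (aR)-3,3′,4,4′-tetrakis(benzyloxy)-6,6′-bis(hydroxymethyl)-[1,1′-biphenyl]-2,2′-diol, via monolactone 3 (not isolated)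
Conditions: 2-methyl-CBS-oxazaborolidine (3 equiv, the enantiomer that gives atropisomer 4), BH3·THF (8 equiv), THF, 0 °C to rt; MeOH, then aq. NaHCO3
Reagents that add atoms: none
Why: CBS (oxazaborolidine–borane) reduction with dynamic kinetic resolution, in which reduction of the first lactone of flat, achiral 2 gives 3, whose remaining six-membered lactone bridge lets the two helical forms of the biaryl interconvert fast, the oxazaborolidine-bound borane reduces one of them preferentially, and ring opening to the tetra-ortho-substituted biaryl locks the axis (aR, with the sense chosen by the reagent enantiomer, by analogy with related lactone-bridged biaryls), while the non-acidic work-up avoids ether formation from the electron-rich benzylic alcohols.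

Step 3
Reactants: 4 (aR)-3,3′,4,4′-tetrakis(benzyloxy)-6,6′-bis(hydroxymethyl)-[1,1′-biphenyl]-2,2′-diol
Product: 5 (aR)-[4,4′,5,5′,6,6′-hexakis(benzyloxy)-[1,1′-biphenyl]-2,2′-diyl]dimethanol
Conditions: BnBr (2.5 equiv), K2CO3, DMF, 50 °C
Reagents that add atoms: benzyl bromide, BrCc1ccccc1
Why: Williamson ether synthesis selective for the two phenols (K2CO3 does not deprotonate the benzylic alcohols), which also removes the phenols that could re-bridge the biaryl.

Step 4
Reactants: 5 (aR)-[4,4′,5,5′,6,6′-hexakis(benzyloxy)-[1,1′-biphenyl]-2,2′-diyl]dimethanol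
Product: 6 (aR)-4,4′,5,5′,6,6′-hexakis(benzyloxy)-[1,1′-biphenyl]-2,2′-dicarbaldehyde
Conditions: (COCl)2, DMSO, CH2Cl2, −78 °C; Et3N, −78 to 0 °C
Reagents that add atoms: none
Why: Swern oxidation, chosen because both alcohols are converted to alkoxysulfonium ions before the base is added, so that no hydroxy aldehyde is present that could close to a seven-membered lactol and be over-oxidised to a lactone.

Step 5
Reactants: 6 (aR)-4,4′,5,5′,6,6′-hexakis(benzyloxy)-[1,1′-biphenyl]-2,2′-dicarbaldehyde
Product: 8 (1R,1′R)-1,1′-[(aR)-4,4′,5,5′,6,6′-hexakis(benzyloxy)-[1,1′-biphenyl]-2,2′-diyl]bis(prop-2-yn-1-ol), via bis(TMS-alkynyl carbinol) 7 (not isolated)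
Conditions: Me2Zn, (R,R)-ProPhenol (cat.), Ph3PO (cat.), TMS-acetylene (excess), toluene, 0 °C; aq. NH4Cl; then K2CO3 (cat.), MeOH, rt
Reagents that add atoms: trimethylsilylacetylene, C#C[Si](C)(C)C
Why: Dinuclear zinc–ProPhenol-catalysed enantioselective alkynylation of both aromatic aldehydes under reagent control (the 1S carbinols of 7 expected with the (R,R)-ligand, otherwise its antipode is used), the two-fold reaction on a C2-symmetric substrate turning minor facial errors into separable diastereomers, after which K2CO3/MeOH removes the silyl groups without touching the carbinol centres, whose descriptor becomes R only because the alkynyl group loses CIP rank.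

Step 6
Reactants: 8 (1R,1′R)-1,1′-[(aR)-4,4′,5,5′,6,6′-hexakis(benzyloxy)-[1,1′-biphenyl]-2,2′-diyl]bis(prop-2-yn-1-ol), 9 3,5-bis(benzyloxy)phenol (two equivalents, one for each carbinol)
Product: 10 (aR)-4,4′,5,5′,6,6′-hexakis(benzyloxy)-2,2′-bis{(1S)-1-[3,5-bis(benzyloxy)phenoxy]prop-2-yn-1-yl}-1,1′-biphenyl
Conditions: 9 (2.4 equiv), PPh3 (2.6 equiv), DIAD (2.6 equiv), toluene, 0 °C to rt
Reagents that add atoms: 3,5-bis(benzyloxy)phenol (compound 9, of which two molecules are incorporated, one at each carbinol carbon), Oc1cc(OCc2ccccc2)cc(OCc2ccccc2)c1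
Why: Two-fold Mitsunobu etherification that consumes two molecules of 9 and loses two molecules of water to PPh3/DIAD, in which each alkoxyphosphonium is displaced by the phenol oxygen of one molecule of 9 with inversion (1R to 1S), which sets the future C2 and C2′ in the configuration of the target, the carbinol carbons carrying no β-hydrogen so that elimination cannot compete and phenols of this type reacting at oxygen under these conditions.

Step 7
Reactants: 10 (aR)-4,4′,5,5′,6,6′-hexakis(benzyloxy)-2,2′-bis{(1S)-1-[3,5-bis(benzyloxy)phenoxy]prop-2-yn-1-yl}-1,1′-biphenyl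
Product: 12 (2R,2′R)-2,2′-[(aR)-4,4′,5,5′,6,6′-hexakis(benzyloxy)-[1,1′-biphenyl]-2,2′-diyl]bis[5,7-bis(benzyloxy)chroman-3-one], via monoketone 11 (not isolated)
Conditions: (Me4tBuXPhos)AuNTf2 (5 mol % per alkyne), 2,6-dichloropyridine N-oxide (1.3 equiv per alkyne), 4 Å MS, 1,2-dichloroethane, rt
Reagents that add atoms: 2,6-dichloropyridine N-oxide, [O-][n+]1c(Cl)cccc1Cl
Why: Each terminal alkyne is activated by the cationic gold catalyst and attacked at its internal carbon by the N-oxide oxygen, N–O cleavage leaves an α-oxo gold carbene at the terminal carbon (future C4), the adjacent ortho carbon of the 3,5-bis(benzyloxy)phenoxy ring (future C4a) attacks it, and rearomatisation with protodeauration gives the chroman-3-one. The closest known reaction type is the gold-catalysed oxidation of aryl propargyl ethers with pyridine N-oxides to chroman-3-ones. Each pyran ring closes through the C4–C4a bond in a six-membered Friedel–Crafts-type attack of the arene on the exocyclic carbene carbon (6-exo with respect to the C=Au bond, formally 6-endo-dig with respect to the alkyne), the two closures following one another through 11, and the second of them is the last ring closure of the route. No new stereocentre is created: C2 and C2′ (set in step 6) and the axis (set in step 2) are not touched, and the new C3 carbonyls are the handles from which C2 controls C3 in step 8. The step needs (a) oxygen transfer to the internal alkyne carbon, secured by the terminal alkyne, (b) capture of the carbene by the phenoxy ring and not by C6′–H of ring B (five-membered alternative) or by an ether oxygen, secured by the two equivalent ortho carbons that are each ortho/para to three oxygens, (c) oxidation faster than direct hydroarylation to a 2H-chromene, favoured by the bulky biarylphosphine ligand and by having the N-oxide present from the start, and (d) no epimerisation at the now enolisable C2, for which the oxidant leaves only the very weakly basic 2,6-dichloropyridine and the crude diketone goes straight into step 8.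

Step 8
Reactants: 12 (2R,2′R)-2,2′-[(aR)-4,4′,5,5′,6,6′-hexakis(benzyloxy)-[1,1′-biphenyl]-2,2′-diyl]bis[5,7-bis(benzyloxy)chroman-3-one]
Product: 13 (2R,3R,2′R,3′R)-2,2′-[(aR)-4,4′,5,5′,6,6′-hexakis(benzyloxy)-[1,1′-biphenyl]-2,2′-diyl]bis[5,7-bis(benzyloxy)chroman-3-ol] (deca-O-benzyl theasinensin C)
Conditions: LiBH(s-Bu)3 (L-Selectride), THF, −78 °C; H2O
Reagents that add atoms: none
Why: Substrate-controlled reduction of 2-aryl-chroman-3-ones with a bulky borohydride, in which hydride adds to each C3 carbonyl from the face opposite the pseudo-equatorial C2 aryl group and gives the axial 3-OH cis to that aryl group (3R), the low temperature keeping the enolisable C2 centres intact.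

Step 9
Reactants: 13 (2R,3R,2′R,3′R)-2,2′-[(aR)-4,4′,5,5′,6,6′-hexakis(benzyloxy)-[1,1′-biphenyl]-2,2′-diyl]bis[5,7-bis(benzyloxy)chroman-3-ol], 14 3,4,5-tris(benzyloxy)benzoic acid
Product: 15 mono-3-O-[3,4,5-tris(benzyloxy)benzoate] of 13 (trideca-O-benzyl theasinensin B)
Conditions: 14 (0.9 equiv), DCC, DMAP (cat.), CH2Cl2, 0 °C to rt
Reagents that add atoms: none
Why: Steglich esterification in which the two C3 hydroxyls are homotopic (exchanged by the C2 axis), so that mono-acylation can give only one compound, the expected statistical mixture with unreacted 13 (recycled) and the bis-gallate (returned to 13 by methanolysis) being separated by chromatography.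

Step 10
Reactants: 15 mono-3-O-[3,4,5-tris(benzyloxy)benzoate] of 13
Product: 16 theasinensin B
Conditions: H2 (1 atm), Pd(OH)2/C, THF/MeOH, rt
Reagents that add atoms: none
Why: Hydrogenolysis of all thirteen benzyl ethers under neutral conditions at room temperature, which should leave the gallate ester, the benzylic C2–O1 bonds, the four stereocentres and the biaryl axis untouched.

**Compound list**

1 | ellagic acid (2,3,7,8-tetrahydroxychromeno[5,4,3-cde]chromene-5,10-dione) | O=C1Oc2c(O)c(O)cc3C(=O)Oc4c(O)c(O)cc1c4c23 | starting material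
2 | 3,3′,4,4′-tetra-O-benzylellagic acid (flat, achiral bis-lactone) | O=C1Oc2c(OCc9ccccc9)c(OCc9ccccc9)cc3C(=O)Oc4c(OCc9ccccc9)c(OCc9ccccc9)cc1c4c23 | intermediate
3 | monolactone: 3,4,8,9-tetrakis(benzyloxy)-10-hydroxy-1-(hydroxymethyl)-6H-benzo[c]chromen-6-one (axis configurationally labile) | O=C1Oc2c(OCc9ccccc9)c(OCc9ccccc9)cc(CO)c2-c2c(O)c(OCc9ccccc9)c(OCc9ccccc9)cc12 | intermediate
4 | (aR)-3,3′,4,4′-tetrakis(benzyloxy)-6,6′-bis(hydroxymethyl)-[1,1′-biphenyl]-2,2′-diol | OCc1cc(OCc9ccccc9)c(OCc9ccccc9)c(O)c1-c1c(CO)cc(OCc9ccccc9)c(OCc9ccccc9)c1O | intermediate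
5 | (aR)-[4,4′,5,5′,6,6′-hexakis(benzyloxy)-[1,1′-biphenyl]-2,2′-diyl]dimethanol | OCc1cc(OCc9ccccc9)c(OCc9ccccc9)c(OCc9ccccc9)c1-c1c(CO)cc(OCc9ccccc9)c(OCc9ccccc9)c1OCc9ccccc9 | intermediate
6 | (aR)-4,4′,5,5′,6,6′-hexakis(benzyloxy)-[1,1′-biphenyl]-2,2′-dicarbaldehyde | O=Cc1cc(OCc9ccccc9)c(OCc9ccccc9)c(OCc9ccccc9)c1-c1c(C=O)cc(OCc9ccccc9)c(OCc9ccccc9)c1OCc9ccccc9 | intermediate
7 | (1S,1′S)-1,1′-[(aR)-4,4′,5,5′,6,6′-hexakis(benzyloxy)-[1,1′-biphenyl]-2,2′-diyl]bis[3-(trimethylsilyl)prop-2-yn-1-ol] | c1(OCc9ccccc9)c(OCc9ccccc9)c(OCc9ccccc9)cc([C@@H](C#C[Si](C)(C)C)O)c1-c1c([C@@H](C#C[Si](C)(C)C)O)cc(OCc9ccccc9)c(OCc9ccccc9)c1OCc9ccccc9 | intermediate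
8 | (1R,1′R)-1,1′-[(aR)-4,4′,5,5′,6,6′-hexakis(benzyloxy)-[1,1′-biphenyl]-2,2′-diyl]bis(prop-2-yn-1-ol) | c1(OCc9ccccc9)c(OCc9ccccc9)c(OCc9ccccc9)cc([C@@H](C#C)O)c1-c1c([C@@H](C#C)O)cc(OCc9ccccc9)c(OCc9ccccc9)c1OCc9ccccc9 | intermediate
9 | 3,5-bis(benzyloxy)phenol | Oc1cc(OCc2ccccc2)cc(OCc2ccccc2)c1 | starting material
10 | (aR)-4,4′,5,5′,6,6′-hexakis(benzyloxy)-2,2′-bis{(1S)-1-[3,5-bis(benzyloxy)phenoxy]prop-2-yn-1-yl}-1,1′-biphenyl | c1(OCc9ccccc9)c(OCc9ccccc9)c(OCc9ccccc9)cc([C@H](C#C)Oc2cc(OCc9ccccc9)cc(OCc9ccccc9)c2)c1-c1c([C@H](C#C)Oc2cc(OCc9ccccc9)cc(OCc9ccccc9)c2)cc(OCc9ccccc9)c(OCc9ccccc9)c1OCc9ccccc9 | intermediate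
11 | monoketone: 10 with one half cyclised to the (2R)-5,7-bis(benzyloxy)chroman-3-one, the other half still the (1S)-propargyl aryl ether | c1(OCc9ccccc9)c(OCc9ccccc9)c(OCc9ccccc9)cc([C@H]2Oc3cc(OCc9ccccc9)cc(OCc9ccccc9)c3CC2=O)c1-c1c([C@H](C#C)Oc2cc(OCc9ccccc9)cc(OCc9ccccc9)c2)cc(OCc9ccccc9)c(OCc9ccccc9)c1OCc9ccccc9 | intermediate
12 | (2R,2′R)-2,2′-[(aR)-4,4′,5,5′,6,6′-hexakis(benzyloxy)-[1,1′-biphenyl]-2,2′-diyl]bis[5,7-bis(benzyloxy)chroman-3-one] | c1(OCc9ccccc9)c(OCc9ccccc9)c(OCc9ccccc9)cc([C@H]2Oc3cc(OCc9ccccc9)cc(OCc9ccccc9)c3CC2=O)c1-c1c([C@H]2Oc3cc(OCc9ccccc9)cc(OCc9ccccc9)c3CC2=O)cc(OCc9ccccc9)c(OCc9ccccc9)c1OCc9ccccc9 | intermediate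
13 | (2R,3R,2′R,3′R)-2,2′-[(aR)-4,4′,5,5′,6,6′-hexakis(benzyloxy)-[1,1′-biphenyl]-2,2′-diyl]bis[5,7-bis(benzyloxy)chroman-3-ol] (deca-O-benzyl theasinensin C, C2-symmetric) | c1(OCc9ccccc9)c(OCc9ccccc9)c(OCc9ccccc9)cc([C@H]2Oc3cc(OCc9ccccc9)cc(OCc9ccccc9)c3C[C@H]2O)c1-c1c([C@H]2Oc3cc(OCc9ccccc9)cc(OCc9ccccc9)c3C[C@H]2O)cc(OCc9ccccc9)c(OCc9ccccc9)c1OCc9ccccc9 | intermediate
14 | 3,4,5-tris(benzyloxy)benzoic acid | OC(=O)c1cc(OCc2ccccc2)c(OCc2ccccc2)c(OCc2ccccc2)c1 | starting material
15 | trideca-O-benzyl theasinensin B (13 with one of its two 3-OH groups esterified by 3,4,5-tris(benzyloxy)benzoic acid; 2R,3R,2′R,3′R, aR) | c1(OCc9ccccc9)c(OCc9ccccc9)c(OCc9ccccc9)cc([C@H]2Oc3cc(OCc9ccccc9)cc(OCc9ccccc9)c3C[C@H]2OC(=O)c4cc(OCc9ccccc9)c(OCc9ccccc9)c(OCc9ccccc9)c4)c1-c1c([C@H]2Oc3cc(OCc9ccccc9)cc(OCc9ccccc9)c3C[C@H]2O)cc(OCc9ccccc9)c(OCc9ccccc9)c1OCc9ccccc9 | intermediate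
16 | theasinensin B | O=C(O[C@@H]1Cc2c(O)cc(O)cc2O[C@@H]1c1cc(O)c(O)c(O)c1-c1c([C@H]2Oc3cc(O)cc(O)c3C[C@H]2O)cc(O)c(O)c1O)c1cc(O)c(O)c(O)c1 | target

**Step count and risks**

Total step count: 10. Longest linear sequence: 10 steps (1 to 16); 9 and 14 are bought.

Three steps most likely to fail:

Step 7. The very electron-rich phenoxy ring may add directly to the gold-activated alkyne (hydroarylation without oxygen transfer), the carbene may be captured by ring B, or C2 may epimerise in the product ketone. Fallback: the hydroarylation is made the intended path. From 10, Ph3PAuNTf2 in CH2Cl2 without oxidant should give, by two-fold 6-endo hydroarylation, the (2S,2′S)-bis(5,7-bis(benzyloxy)-2H-chromene) F1 (same spatial arrangement at C2 as in 10). Hydroboration–oxidation (BH3·THF; NaOH, H2O2) places boron on C3 anti to the C2 aryl group and should give the 2,3-trans bis(flavan-3-ol) F2. Dess–Martin oxidation then returns to 12, from which step 8 sets the cis relationship.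

Step 2. The atropo-selection of the oxazaborolidine reduction may be insufficient, or the axis may leak through translactonisation in 3. Fallback: auxiliary control with separation. From 2, sodium (1R,2S,5R)-menthoxide in THF opens both lactones to the bis(menthyl ester) diphenol; the atropo-diastereomers are separated, and the aR isomer, bis[(1R,2S,5R)-menthyl] (aR)-4,4′,5,5′-tetrakis(benzyloxy)-6,6′-dihydroxy-[1,1′-biphenyl]-2,2′-dicarboxylate F3, is reduced with LiAlH4 to 4. The reduction is run promptly after separation, before the free phenols can re-close the lactones.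

Step 6. The oxyphosphonium at the electron-rich benzylic and propargylic carbon may ionise, with loss of configuration, or the hindered centres may react sluggishly so that only one of the two carbinols is etherified. Fallback: an enantioconvergent copper-catalysed propargylic etherification. From 8, Ac2O, pyridine and DMAP give the (1R,1′R)-bis(acetate) F4. With (CuOTf)2·C6H6, the Ph-pybox enantiomer that gives the 1S ether, iPr2NEt and 9 (two equivalents or more), this should react through planar copper allenylidenes to give 10. Since the catalyst sets C2 whatever the carbinol configuration, this also absorbs incomplete selectivity in step 5.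

Further compounds
F1 | step 7 | (2S,2′S)-2,2′-[(aR)-4,4′,5,5′,6,6′-hexakis(benzyloxy)-[1,1′-biphenyl]-2,2′-diyl]bis[5,7-bis(benzyloxy)-2H-chromene] | c1(OCc9ccccc9)c(OCc9ccccc9)c(OCc9ccccc9)cc([C@H]2Oc3cc(OCc9ccccc9)cc(OCc9ccccc9)c3C=C2)c1-c1c([C@H]2Oc3cc(OCc9ccccc9)cc(OCc9ccccc9)c3C=C2)cc(OCc9ccccc9)c(OCc9ccccc9)c1OCc9ccccc9
F2 | step 7 | (2R,3S,2′R,3′S)-2,2′-[(aR)-4,4′,5,5′,6,6′-hexakis(benzyloxy)-[1,1′-biphenyl]-2,2′-diyl]bis[5,7-bis(benzyloxy)chroman-3-ol] (2,3-trans) | c1(OCc9ccccc9)c(OCc9ccccc9)c(OCc9ccccc9)cc([C@H]2Oc3cc(OCc9ccccc9)cc(OCc9ccccc9)c3C[C@@H]2O)c1-c1c([C@H]2Oc3cc(OCc9ccccc9)cc(OCc9ccccc9)c3C[C@@H]2O)cc(OCc9ccccc9)c(OCc9ccccc9)c1OCc9ccccc9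
F3 | step 2 | bis[(1R,2S,5R)-menthyl] (aR)-4,4′,5,5′-tetrakis(benzyloxy)-6,6′-dihydroxy-[1,1′-biphenyl]-2,2′-dicarboxylate | CC(C)[C@@H]1CC[C@@H](C)C[C@H]1OC(=O)c1cc(OCc9ccccc9)c(OCc9ccccc9)c(O)c1-c1c(C(=O)O[C@@H]2C[C@H](C)CC[C@H]2C(C)C)cc(OCc9ccccc9)c(OCc9ccccc9)c1O
F4 | step 6 | (1R,1′R)-[(aR)-4,4′,5,5′,6,6′-hexakis(benzyloxy)-[1,1′-biphenyl]-2,2′-diyl]bis(prop-2-yne-1,1-diyl) diacetate | c1(OCc9ccccc9)c(OCc9ccccc9)c(OCc9ccccc9)cc([C@@H](C#C)OC(C)=O)c1-c1c([C@@H](C#C)OC(C)=O)cc(OCc9ccccc9)c(OCc9ccccc9)c1OCc9ccccc9
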